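**Plan**

Numbering (decalin of the target): C1 = C(CH3)(CH2Ar), C2 = CH(CH3), C3, C4, C4a = ring-fusion CH, C5 = C(=CH2), C6–C8, C8a = ring-fusion C(CH3). Ring A = C4a, C5–C8, C8a. Ring B = C1–C4, C4a, C8a. β = the face of the C8a methyl group.
Cuts: C5=CH2 goes back to a C5 ketone. The benzylic CH2 goes back to a carbinol, and the C1–CH(OH)Ar bond is then cut to an aryl aldehyde and a cyclic allylsilane. C4a–H goes back to an enone. Last, C3–C4 and C4a–C8a are cut together.
Enabling feature: ring B is a six-membered ring whose two-carbon edge C4–C4a adjoins the sp2 carbon C5 of ring A (a latent carbonyl). Its four-carbon edge C3–C2–C1–C8a can be a diene, and C4a and C8a are bridged by C5–C8, a four-atom tether. The double cut therefore opens both rings to an acyclic, achiral dienyl ynone.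
Forward: the chain is assembled first (stereodefined tetrasubstituted alkene, ester to 2-(silylmethyl)diene, ynone). One intramolecular Diels–Alder reaction then closes rings A and B together. The arene is joined afterwards at C1, the more hindered of the two vicinal quaternary carbons.
Stereochemistry: C8a comes from a chiral Lewis acid in the cycloaddition and then relays. C4a is set by protonation anti to the C8a methyl, and C1 by electrophile attack anti to the C8a methyl. C2 is set by hydrogenation directed from the α face by the carbinol OH, which gives the axial, contra-thermodynamic methyl group.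
Helpers and their removal: the CH2SiMe3 group activates the diene, makes C1 nucleophilic, and its carbon ends as the C2 methyl. The C5 carbonyl activates the dienophile and becomes the methylene group. The alkyne level keeps the dienophile slim and is reduced in step 9. The carbinol OH directs the hydrogenation and is removed in step 13.

Key step: step 8

Assumption: the sense of induction in step 8 is not assigned in advance; both antipodes of the catalyst are available, so whichever is found to deliver the drawn enantiomer is used.

**Step 1**
Reactants: 1 methyl 2-methyl-3-oxobutanoate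
Product: 2 methyl (E)-2-methyl-3-(tosyloxy)but-2-enoate
Conditions: TsCl, N-methylimidazole, Et3N, CH2Cl2, 0 °C to rt
Reagents that add atoms: p-toluenesulfonyl chloride Cc1ccc(S(=O)(=O)Cl)cc1
Why: O-sulfonylation of the β-keto ester enolate by the N-sulfonylimidazolium species from TsCl and N-methylimidazole; with a non-chelating amine base the enolate should react in the geometry that places OTs and CO2Me on opposite sides (E), which fixes the alkene geometry the diene needs later.

**Step 2**
Reactants: 2 methyl (E)-2-methyl-3-(tosyloxy)but-2-enoate; 3 tert-butyl(4-iodobutoxy)dimethylsilane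
Product: 5 methyl (E)-7-[(tert-butyldimethylsilyl)oxy]-2,3-dimethylhept-2-enoate, via alkylzinc iodide 4 (not isolated)
Conditions: 3, Zn dust, LiCl, THF, 40 °C; then 2, PdCl2(dppf) (3 mol%), THF, 50 °C
Reagents that add atoms: none
Why: Negishi coupling, in which oxidative addition of the ester-activated alkenyl tosylate and reductive elimination at divalent palladium are both stereoretentive, so the four-carbon chain should end up trans to the ester, while the chelating dppf ligand holds back β-hydride elimination of the primary alkyl group.

**Step 3**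
Reactants: 5 methyl (E)-7-[(tert-butyldimethylsilyl)oxy]-2,3-dimethylhept-2-enoate
Product: 7 (E)-tert-butyl({5,6-dimethyl-7-[(trimethylsilyl)methyl]octa-5,7-dien-1-yl}oxy)dimethylsilane, via bis(silylmethyl)carbinol 6 (not isolated)
Conditions: Me3SiCH2MgCl (4 equiv), CeCl3 (4 equiv), THF, −78 °C to rt; aq NH4Cl; then silica gel, CH2Cl2, rt
Reagents that add atoms: (trimethylsilyl)methylmagnesium chloride C[Si](C)(C)C[Mg]Cl
Why: the weakly basic organocerium reagent adds twice to the hindered conjugated ester without enolising the intermediate α-silyl ketone, and Peterson elimination of one Me3SiOH from the tertiary carbinol on silica gel gives the 2-(silylmethyl)-1,3-diene with the tetrasubstituted alkene untouched.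

**Step 4**
Reactants: 7 (E)-tert-butyl({5,6-dimethyl-7-[(trimethylsilyl)methyl]octa-5,7-dien-1-yl}oxy)dimethylsilane
Product: 8 (E)-5,6-dimethyl-7-[(trimethylsilyl)methyl]octa-5,7-dien-1-ol
Conditions: Bu4NF, THF, 0 °C
Reagents that add atoms: none
Why: fluoride-induced desilylation is much faster at the oxygen-bound silicon of the primary silyl ether than at the allylic carbon-bound silicon at 0 °C, so only the alcohol is released.

**Step 5**
Reactants: 8 (E)-5,6-dimethyl-7-[(trimethylsilyl)methyl]octa-5,7-dien-1-ol
Product: 9 (E)-5,6-dimethyl-7-[(trimethylsilyl)methyl]octa-5,7-dienal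
Conditions: Pr4N[RuO4] (5 mol%), N-methylmorpholine N-oxide, 4 Å molecular sieves, CH2Cl2, rt
Reagents that add atoms: none
Why: Ley–Griffith oxidation is neutral and stops at the aldehyde, so the acid-sensitive dienylsilane should survive.

**Step 6**
Reactants: 9 (E)-5,6-dimethyl-7-[(trimethylsilyl)methyl]octa-5,7-dienal
Product: 10 (E)-7,8-dimethyl-9-[(trimethylsilyl)methyl]deca-7,9-dien-1-yn-3-ol (racemic)
Conditions: HC≡CMgBr, THF, −20 to 0 °C
Reagents that add atoms: ethynylmagnesium bromide C#C[Mg]Br
Why: Grignard 1,2-addition of the acetylide to the unhindered aldehyde gives the propargylic alcohol as a racemate, which does not matter because this stereocentre is erased in step 7.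

**Step 7**
Reactants: 10 (E)-7,8-dimethyl-9-[(trimethylsilyl)methyl]deca-7,9-dien-1-yn-3-ol
Product: 11 (E)-7,8-dimethyl-9-[(trimethylsilyl)methyl]deca-7,9-dien-1-yn-3-one
Conditions: activated MnO2 (excess), CH2Cl2, rt
Reagents that add atoms: none
Why: activated MnO2 oxidises the propargylic alcohol under neutral and amine-free conditions, which avoids conjugate addition to the sensitive terminal ynone.

**Step 8**
Reactants: 11 (E)-7,8-dimethyl-9-[(trimethylsilyl)methyl]deca-7,9-dien-1-yn-3-one
Product: 12 (R)-4a,5-dimethyl-6-[(trimethylsilyl)methyl]-3,4,4a,7-tetrahydronaphthalen-1(2H)-one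
Conditions: 3,3-diphenyl-1-(2-methylphenyl)tetrahydro-1H,3H-pyrrolo[1,2-c][1,3,2]oxazaborole (10 mol%; the antipode that gives the (R)-enone), AlBr3 (8 mol%), CH2Cl2 (0.01 M), −40 to −20 °C
Reagents that add atoms: none
Why: Coordination of the chiral boron Lewis acid to the ynone carbonyl lowers the LUMO of the triple bond, and the tethered diene adds across it in a concerted but asynchronous [4+2] cycloaddition in which the C3–C4 bond, between the two unsubstituted termini that carry the largest frontier coefficients, runs ahead of the hindered C4a–C8a bond. The closest known reaction types are the type 1 intramolecular Diels–Alder reaction of 1,7,9-decatrien-3-ones and the enantioselective Diels–Alder reaction of acetylenic ketones catalysed by activated oxazaborolidines. Ring B closes as the new cycloadduct ring that holds both new bonds, and ring A closes at the same moment through the C4a–C8a bond as the six-membered ring that contains the carbonyl carbon and the three methylene groups, the fused mode being the only one a four-atom tether allows. The only new stereocentre, quaternary C8a, is set by the catalyst, which shields one face of the bound ynone so that the diene can fold over the other face only. Regiochemistry is fixed by the tether and is matched electronically by the CH2SiMe3 and alkyl donors, the bulky C2 substituent pushes the fully substituted diene towards the cisoid conformer, and the slim sp-hybridised dienophile lets the diene terminus with its inward-pointing methyl group reach bonding distance. The aprotic activator AlBr3 is chosen so that no strong Brønsted acid is present to protodesilylate the dienylsilane.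

**Step 9**
Reactants: 12 (R)-4a,5-dimethyl-6-[(trimethylsilyl)methyl]-3,4,4a,7-tetrahydronaphthalen-1(2H)-one
Product: 14 (4aS,8aR)-4a,5-dimethyl-6-[(trimethylsilyl)methyl]-3,4,4a,7,8,8a-hexahydronaphthalen-1(2H)-one, via copper enolate 13 (not isolated)
Conditions: [(Ph3P)CuH]6 (0.4 equiv), degassed H2O (5 equiv), toluene, rt
Reagents that add atoms: none
Why: copper hydride conjugate reduction of the s-cis enone puts hydride on C4 and gives the C5–C4a enolate regiospecifically, and its protonation should occur on the α face of C4a, because the β trajectory is nearly eclipsed with the axial C8a methyl group while the α trajectory is staggered, to give the trans ring fusion, which at this stage (C1 and C2 still sp2) should also be the more stable epimer.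

**Step 10**
Reactants: 15 methyl 3-formyl-4-hydroxybenzoate
Product: 16 methyl 3-formyl-4-(methoxymethoxy)benzoate
Conditions: MeOCH2Cl, i-Pr2NEt, CH2Cl2, 0 °C to rt
Reagents that add atoms: chloromethyl methyl ether COCCl
Why: O-alkylation of the acidic phenol (Williamson type) masks the proton that would otherwise release acid from the Lewis acid and protodesilylate the allylsilane in step 11.

**Step 11**
Reactants: 14 (4aS,8aR)-4a,5-dimethyl-6-[(trimethylsilyl)methyl]-3,4,4a,7,8,8a-hexahydronaphthalen-1(2H)-one; 16 methyl 3-formyl-4-(methoxymethoxy)benzoate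
Product: 17 methyl 3-{hydroxy[(1R,4aR,8aS)-1,8a-dimethyl-2-methylidene-5-oxodecahydronaphthalen-1-yl]methyl}-4-(methoxymethoxy)benzoate (carbinol carbon: either configuration)
Conditions: BF3·OEt2 (1.2 equiv), CH2Cl2, −78 to −40 °C; aq NaHCO3
Reagents that add atoms: none
Why: Hosomi–Sakurai allylation, in which the BF3-activated aldehyde, far more electrophilic than the C5 ketone, is attacked by the γ-carbon C1 of the allylsilane on the α face, anti to the pseudoaxial C8a methyl group of the trans-fused half-chair, which sets quaternary C1 (CH3 β, carbinol carbon α) and moves the double bond to the exocyclic position at C2 with loss of silicon, while the carbinol configuration is of no consequence because that centre is removed in step 13.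

**Step 12**
Reactants: 17 methyl 3-{hydroxy[(1R,4aR,8aS)-1,8a-dimethyl-2-methylidene-5-oxodecahydronaphthalen-1-yl]methyl}-4-(methoxymethoxy)benzoate
Product: 18 methyl 3-{hydroxy[(1R,2S,4aR,8aS)-1,2,8a-trimethyl-5-oxodecahydronaphthalen-1-yl]methyl}-4-(methoxymethoxy)benzoate
Conditions: [Ir(cod)(PCy3)(py)]PF6 (10 mol%), H2 (1 atm), CH2Cl2, rt
Reagents that add atoms: none
Why: hydroxyl-directed homogeneous hydrogenation, in which the cationic iridium catalyst binds the homoallylic hydroxyl group on the α-axial C1 substituent and therefore delivers hydrogen to the α face of the C2 methylidene group, which sets C2 with its methyl group β and axial, the contra-thermodynamic arrangement that an undirected or radical reduction would not be expected to give.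

**Step 13**
Reactants: 18 methyl 3-{hydroxy[(1R,2S,4aR,8aS)-1,2,8a-trimethyl-5-oxodecahydronaphthalen-1-yl]methyl}-4-(methoxymethoxy)benzoate
Product: 19 methyl 4-hydroxy-3-{[(1R,2S,4aR,8aS)-1,2,8a-trimethyl-5-oxodecahydronaphthalen-1-yl]methyl}benzoate
Conditions: Et3SiH (6 equiv), CF3CO2H, CH2Cl2, 0 °C
Reagents that add atoms: none
Why: ionic hydrogenation, in which trifluoroacetic acid ionises the carbinol to a benzylic cation stabilised by the ortho oxygen (so that a 1,2-shift from the neighbouring quaternary carbon is uphill), triethylsilane traps it as CH2, the methoxymethyl acetal is cleaved and reduced in the same medium, and the short contact at 0 °C should leave the dialkyl ketone and its α-stereocentre C4a untouched.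

**Step 14**
Reactants: 19 methyl 4-hydroxy-3-{[(1R,2S,4aR,8aS)-1,2,8a-trimethyl-5-oxodecahydronaphthalen-1-yl]methyl}benzoate
Product: 20 methyl 4-hydroxy-3-{[(1R,2S,4aS,8aS)-1,2,8a-trimethyl-5-methylidenedecahydronaphthalen-1-yl]methyl}benzoate (target)
Conditions: Zn, CH2Br2, TiCl4 (pre-aged reagent, excess), THF–CH2Cl2, 0 °C to rt
Reagents that add atoms: dibromomethane BrCBr
Why: Lombardo-type methylenation with the non-basic geminal dizinc–titanium reagent converts the ketone into the exocyclic methylene group without enolisation, which matters because trans ketone 19 with its syn-diaxial methyl groups is expected to be less stable than its C4a epimer, and the reagent leaves the aryl ester alone while the free phenol only consumes extra reagent.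

**Compound list**

1 | methyl 2-methyl-3-oxobutanoate | CC(=O)C(C)C(=O)OC | starting material
2 | methyl (E)-2-methyl-3-(tosyloxy)but-2-enoate | COC(=O)/C(C)=C(/OS(=O)(=O)c1ccc(C)cc1)C | intermediate
3 | tert-butyl(4-iodobutoxy)dimethylsilane | CC(C)(C)[Si](C)(C)OCCCCI | starting material
4 | {4-[(tert-butyldimethylsilyl)oxy]butyl}zinc iodide | CC(C)(C)[Si](C)(C)OCCCC[Zn]I | intermediate
5 | methyl (E)-7-[(tert-butyldimethylsilyl)oxy]-2,3-dimethylhept-2-enoate | COC(=O)/C(C)=C(/CCCCO[Si](C)(C)C(C)(C)C)C | intermediate
6 | (E)-8-[(tert-butyldimethylsilyl)oxy]-3,4-dimethyl-1-(trimethylsilyl)-2-[(trimethylsilyl)methyl]oct-3-en-2-ol | CC(C)(C)[Si](C)(C)OCCCC/C(C)=C(/C(O)(C[Si](C)(C)C)C[Si](C)(C)C)C | intermediate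
7 | (E)-tert-butyl({5,6-dimethyl-7-[(trimethylsilyl)methyl]octa-5,7-dien-1-yl}oxy)dimethylsilane | CC(C)(C)[Si](C)(C)OCCCC/C(C)=C(/C(=C)C[Si](C)(C)C)C | intermediate
8 | (E)-5,6-dimethyl-7-[(trimethylsilyl)methyl]octa-5,7-dien-1-ol | OCCCC/C(C)=C(/C(=C)C[Si](C)(C)C)C | intermediate
9 | (E)-5,6-dimethyl-7-[(trimethylsilyl)methyl]octa-5,7-dienal | O=CCCC/C(C)=C(/C(=C)C[Si](C)(C)C)C | intermediate
10 | (E)-7,8-dimethyl-9-[(trimethylsilyl)methyl]deca-7,9-dien-1-yn-3-ol (racemic) | C#CC(O)CCC/C(C)=C(/C(=C)C[Si](C)(C)C)C | intermediate
11 | (E)-7,8-dimethyl-9-[(trimethylsilyl)methyl]deca-7,9-dien-1-yn-3-one | C#CC(=O)CCC/C(C)=C(/C(=C)C[Si](C)(C)C)C | intermediate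
12 | (R)-4a,5-dimethyl-6-[(trimethylsilyl)methyl]-3,4,4a,7-tetrahydronaphthalen-1(2H)-one | O=C1CCC[C@@]2(C)C1=CCC(C[Si](C)(C)C)=C2C | intermediate
13 | copper enolate of 14 (C5–C4a enolate, phosphine ligands omitted) | [Cu]OC=1CCC[C@@]2(C)C1CCC(C[Si](C)(C)C)=C2C | intermediate
14 | (4aS,8aR)-4a,5-dimethyl-6-[(trimethylsilyl)methyl]-3,4,4a,7,8,8a-hexahydronaphthalen-1(2H)-one (trans-fused) | O=C1CCC[C@@]2(C)[C@H]1CCC(C[Si](C)(C)C)=C2C | intermediate
15 | methyl 3-formyl-4-hydroxybenzoate | COC(=O)c1ccc(O)c(C=O)c1 | starting material
16 | methyl 3-formyl-4-(methoxymethoxy)benzoate | COCOc1ccc(C(=O)OC)cc1C=O | intermediate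
17 | methyl 3-{hydroxy[(1R,4aR,8aS)-1,8a-dimethyl-2-methylidene-5-oxodecahydronaphthalen-1-yl]methyl}-4-(methoxymethoxy)benzoate (carbinol carbon undefined) | O=C1CCC[C@@]2(C)[C@H]1CCC(=C)[C@@]2(C)C(O)c1cc(C(=O)OC)ccc1OCOC | intermediate
18 | methyl 3-{hydroxy[(1R,2S,4aR,8aS)-1,2,8a-trimethyl-5-oxodecahydronaphthalen-1-yl]methyl}-4-(methoxymethoxy)benzoate (carbinol carbon undefined) | O=C1CCC[C@@]2(C)[C@H]1CC[C@H](C)[C@@]2(C)C(O)c1cc(C(=O)OC)ccc1OCOC | intermediate
19 | methyl 4-hydroxy-3-{[(1R,2S,4aR,8aS)-1,2,8a-trimethyl-5-oxodecahydronaphthalen-1-yl]methyl}benzoate | O=C1CCC[C@@]2(C)[C@H]1CC[C@H](C)[C@@]2(C)Cc1cc(C(=O)OC)ccc1O | intermediate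
20 | methyl 4-hydroxy-3-{[(1R,2S,4aS,8aS)-1,2,8a-trimethyl-5-methylidenedecahydronaphthalen-1-yl]methyl}benzoate | C=C1CCC[C@@]2(C)[C@H]1CC[C@H](C)[C@@]2(C)Cc1cc(C(=O)OC)ccc1O | target

**Step count and risks**

Total step count: 14. Longest linear sequence: 13 (steps 1–9 and 11–14).

**Step 8.**
- What may go wrong: the diene terminus with the inward-pointing methyl group may react too slowly at the temperatures at which the catalyst discriminates. Protodesilylation of the dienylsilane, oligomerisation of the terminal ynone, or an unselective background cycloaddition could then take over.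
- Fallback: this replaces LUMO lowering by substrate control under a neutral metal catalyst.
  - It sets out from 11. Reduction with (R)-B-isopinocampheyl-9-borabicyclo[3.3.1]nonane gives the (3R)-propargylic alcohol F1.
  - TBSCl and imidazole convert it into the silyl ether F2.
  - The rhodium-catalysed intramolecular [4+2] cycloaddition of this unactivated dienyne ([Rh(cod)(C10H8)]SbF6, ClCH2CH2Cl, rt) should give the bicyclic diene silyl ether F3. In it the silyloxy group takes the equatorial position on the forming ring A to avoid a syn-diaxial contact with the C8a methyl group, and so relays its configuration to C8a.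
  - Bu4NF releases the allylic alcohol F4, and MnO2 brings the sequence back to 12.

**Step 11.**
- What may go wrong: congestion at C1 may slow the addition so much that protodesilylation of the allylsilane wins, because the bond forms next to quaternary C8a with an ortho-substituted aryl aldehyde.
- Fallback: this uses the smallest possible electrophile first and joins the arene afterwards.
  - It sets out from 14. Paraformaldehyde and Me2AlCl (CH2Cl2, −78 to 0 °C) give the primary homoallylic alcohol F5.
  - Its unhindered hydroxyl group is also a better ligand for iridium, which covers weak direction in step 12. It directs the hydrogenation ([Ir(cod)(PCy3)(py)]PF6, H2, CH2Cl2) to the saturated alcohol F6.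
  - An Appel reaction (I2, PPh3, imidazole, toluene) gives the neopentyl iodide F7.
  - Nickel-catalysed reductive cross-electrophile coupling with commercial methyl 3-iodo-4-hydroxybenzoate (NiI2, 4,4'-di-tert-butyl-2,2'-bipyridine, Zn, N,N-dimethylacetamide) comes back to the route at 19, bypassing steps 12 and 13.

**Step 14.**
- What may go wrong: attack at the carbonyl group flanked by the ring fusion may be slow, and the phenol consumes reagent. Lewis acid-induced enolisation could also epimerise C4a to the more stable cis-fused series.
- Fallback: this is a two-stage Peterson olefination.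
  - It sets out from 19. Excess Me3SiCH2MgCl and CeCl3 (THF, −78 to 0 °C) first form the phenoxide, which also deactivates the para ester, and then add to the ketone to give the β-hydroxysilane F8.
  - In F8, C4a is no longer epimerisable. Elimination with KH in THF comes back at 20.

Further compounds
F1 | step 8 | (3R,7E)-7,8-dimethyl-9-[(trimethylsilyl)methyl]deca-7,9-dien-1-yn-3-ol | C#C[C@H](O)CCC/C(C)=C(/C(=C)C[Si](C)(C)C)C
F2 | step 8 | tert-butyldimethylsilyl ether of F1 | C#C[C@H](O[Si](C)(C)C(C)(C)C)CCC/C(C)=C(/C(=C)C[Si](C)(C)C)C
F3 | step 8 | (1R,4aR)-1-[(tert-butyldimethylsilyl)oxy]-4a,5-dimethyl-6-[(trimethylsilyl)methyl]-1,2,3,4,4a,7-hexahydronaphthalene | CC(C)(C)[Si](C)(C)O[C@@H]1CCC[C@@]2(C)C1=CCC(C[Si](C)(C)C)=C2C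
F4 | step 8 | (1R,4aR)-4a,5-dimethyl-6-[(trimethylsilyl)methyl]-1,2,3,4,4a,7-hexahydronaphthalen-1-ol | O[C@@H]1CCC[C@@]2(C)C1=CCC(C[Si](C)(C)C)=C2C
F5 | step 11 | [(1R,4aR,8aS)-1,8a-dimethyl-2-methylidene-5-oxodecahydronaphthalen-1-yl]methanol | O=C1CCC[C@@]2(C)[C@H]1CCC(=C)[C@@]2(C)CO
F6 | step 11 | [(1R,2S,4aR,8aS)-1,2,8a-trimethyl-5-oxodecahydronaphthalen-1-yl]methanol | O=C1CCC[C@@]2(C)[C@H]1CC[C@H](C)[C@@]2(C)CO
F7 | step 11 | neopentyl iodide from F6, (1R,2S,4aR,8aS)-1-(iodomethyl)-1,2,8a-trimethyl-5-oxodecahydronaphthalene (target numbering) | O=C1CCC[C@@]2(C)[C@H]1CC[C@H](C)[C@@]2(C)CI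
F8 | step 14 | methyl 4-hydroxy-3-{[(1R,2S,4aR,8aS)-5-hydroxy-1,2,8a-trimethyl-5-[(trimethylsilyl)methyl]decahydronaphthalen-1-yl]methyl}benzoate (C5 undefined) | C[Si](C)(C)CC1(O)CCC[C@@]2(C)[C@H]1CC[C@H](C)[C@@]2(C)Cc1cc(C(=O)OC)ccc1O
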